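The route rests on cutting the C5–O bond of the open-chain anti-1,3-diol. Because the C3 and C5 oxygens flank the C4 methylene, the C3 hydroxyl of an (E)-allylic alcohol can steer an oxygen atom onto C4=C5, and the unwanted oxygen at C4 is later replaced by hydride. In a single operation a titanium–tartrate epoxidation, whose ligand and substrate chirality reinforce each other, makes the C4–O and C5–O bonds, closes the C4–C5–O oxirane and fixes C4 and C5, while slow-reacting (R)-alcohol is left behind. The precursor is (S,E)-1-(4-benzyloxy-3-methoxyphenyl)tetradec-4-en-3-ol, from asymmetric alkenylzinc addition to a 3-arylpropanal; the guaiacyl ring is only a benzyl-protected spectator.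

Key step: step 4

Assumption (numbering): the chain is numbered as a tetradecane with C1 benzylic, so the target is the (3S,5S) anti diol.
Assumption (chemistry): the isoborneol amino alcohol is taken to send an alkenyl group to the same aldehyde face as an alkyl group, so the (2R) ligand is specified for Re-face attack; if the sense is the reverse, its mirror image is used with no other change.

Step 1
Reactants: 1 3-(4-hydroxy-3-methoxyphenyl)propan-1-ol (dihydroconiferyl alcohol); 2 benzyl bromide
Product: 3 3-(4-benzyloxy-3-methoxyphenyl)propan-1-ol
Conditions: K2CO3 (1.5 equiv), acetone, reflux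
Reagents that add atoms: none
Why: Williamson ether synthesis, in which K2CO3 deprotonates only the phenol and not the primary alcohol, so the phenoxide should displace bromide from benzyl bromide chemoselectively.

Step 2
Reactants: 3 3-(4-benzyloxy-3-methoxyphenyl)propan-1-ol
Product: 4 3-(4-benzyloxy-3-methoxyphenyl)propanal
Conditions: TEMPO (10 mol%), PhI(OAc)2 (1.1 equiv), CH2Cl2, rt
Reagents that add atoms: none
Why: TEMPO-catalysed oxidation with PhI(OAc)2 as terminal oxidant takes a primary alcohol to the aldehyde through the oxoammonium ion and stops there under anhydrous conditions, leaving both aryl ethers untouched; the enolisable aldehyde is used without storage.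

Step 3
Reactants: 4 3-(4-benzyloxy-3-methoxyphenyl)propanal; 5 undec-1-yne
Product: 8 (S,E)-1-(4-benzyloxy-3-methoxyphenyl)tetradec-4-en-3-ol, via (E)-dicyclohexyl(undec-1-enyl)borane 6 (not isolated), via (E)-ethyl(undec-1-enyl)zinc 7 (not isolated)
Conditions: 5 (1.3 equiv), Cy2BH (1.3 equiv; from BH3·SMe2 and cyclohexene), hexane, 0 °C to rt; Et2Zn (1.4 equiv), −78 °C; (+)-MIB [(2R)-3-exo-morpholinoisoborneol] (4 mol%), then 4 added slowly, −10 °C; aq. NH4Cl
Reagents that add atoms: none
Why: Syn, anti-Markovnikov hydroboration gives the (E)-alkenylborane, boron-to-zinc exchange keeps that geometry, and the zinc aminoalkoxide of (+)-MIB should carry the alkenyl group to the Re face of the aldehyde through the usual bimetallic six-membered transition state, so C3 is set (S) by the ligand (catalytic asymmetric alkenylzinc addition to an aldehyde); the boron route is preferred to a zirconium one because no Lewis-acidic metallocene is present to drive a racemic background addition.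

Step 4
Reactants: 8 (S,E)-1-(4-benzyloxy-3-methoxyphenyl)tetradec-4-en-3-ol
Product: 9 (3S,4S,5S)-1-(4-benzyloxy-3-methoxyphenyl)-4,5-epoxytetradecan-3-ol (erythro, trans-oxirane)
Conditions: Ti(OiPr)4 (15 mol%), L-(+)-DIPT (20 mol%), TBHP in decane (just under 1 equiv, matched to the (S)-content of 8), 4 Å molecular sieves, CH2Cl2, −20 °C
Reagents that add atoms: tert-butyl hydroperoxide, CC(C)(C)OO
Why: Isopropoxide exchange puts the C3 alkoxide and an η2-bound tert-butylperoxide on the same tetravalent titanium of the dimeric Ti–tartrate complex, and the C4=C5 π bond attacks the activated peroxide oxygen along the O–O axis in a spiro transition state, so both C–O bonds form suprafacially in one step and the E geometry becomes a trans oxirane. The closest known reaction type is the Sharpless asymmetric epoxidation of secondary (E)-allylic alcohols as it is run in kinetic resolutions, applied here to an already enriched alcohol. The oxirane, the only ring formed, closes by concerted [2+1] oxygen-atom transfer to the alkene and not by stepwise closure of an open intermediate. C4 and C5 are controlled by the L-(+)-tartrate, which opens the alkene face that leads to the (4S,5S) oxirane, and the C3 (S) centre reinforces this: with O3 on titanium the C2 chain lies beside the small C5–H and the C3–H points at the tartrate ester, so the erythro (3S,4S,5S) isomer should form fast. The step needs alkene face selectivity, secured by this matched pairing, and chemoselectivity for the allylic alkene over the electron-rich arene, secured because oxygen is transferred only within the titanium-bound alkoxide. Any (R)-alcohol carried over from step 3 would have to push its C2 chain into the ligand, should react far more slowly, and is removed as unchanged alcohol by chromatography.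

Step 5
Reactants: 9 (3S,4S,5S)-1-(4-benzyloxy-3-methoxyphenyl)-4,5-epoxytetradecan-3-ol
Product: 10 (3S,5S)-1-(4-benzyloxy-3-methoxyphenyl)tetradecane-3,5-diol
Conditions: NaAlH2(OCH2CH2OCH3)2 (2.5 equiv), THF, 0 °C to rt; aq. NaOH
Reagents that add atoms: none
Why: Reductive opening of a 2,3-epoxy alcohol by an alkoxyaluminium hydride, in which the C3 alkoxide binds aluminium with loss of H2 and the tethered Al–H attacks the nearer oxirane carbon C4 in SN2 fashion, so C4 becomes a methylene group, the C5–O bond keeps its configuration and the anti (3S,5S) diol should result.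

Step 6
Reactants: 10 (3S,5S)-1-(4-benzyloxy-3-methoxyphenyl)tetradecane-3,5-diol
Product: 11 (3S,5S)-1-(4-hydroxy-3-methoxyphenyl)tetradecane-3,5-diol
Conditions: H2 (1 atm), 10% Pd/C, EtOAc, rt
Reagents that add atoms: none
Why: Hydrogenolysis of the benzyl aryl ether over palladium frees the phenol under neutral conditions in which the secondary alcohols, the aryl methyl ether and both stereocentres are inert, and no alkene remains to be reduced.

Compound list
1 | 3-(4-hydroxy-3-methoxyphenyl)propan-1-ol (dihydroconiferyl alcohol) | OCCCc1ccc(O)c(OC)c1 | starting material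
2 | benzyl bromide | BrCc1ccccc1 | starting material
3 | 3-(4-benzyloxy-3-methoxyphenyl)propan-1-ol | OCCCc1ccc(OCc2ccccc2)c(OC)c1 | intermediate
4 | 3-(4-benzyloxy-3-methoxyphenyl)propanal | O=CCCc1ccc(OCc2ccccc2)c(OC)c1 | intermediate
5 | undec-1-yne | C#CCCCCCCCCC | starting material
6 | (E)-dicyclohexyl(undec-1-enyl)borane | CCCCCCCCC/C=C/B(C1CCCCC1)C1CCCCC1 | intermediate (not isolated)
7 | (E)-ethyl(undec-1-enyl)zinc | CCCCCCCCC/C=C/[Zn]CC | intermediate (not isolated)
8 | (S,E)-1-(4-benzyloxy-3-methoxyphenyl)tetradec-4-en-3-ol | CCCCCCCCC/C=C/[C@@H](O)CCc1ccc(OCc2ccccc2)c(OC)c1 | intermediate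
9 | (3S,4S,5S)-1-(4-benzyloxy-3-methoxyphenyl)-4,5-epoxytetradecan-3-ol | CCCCCCCCC[C@@H]1O[C@H]1[C@@H](O)CCc1ccc(OCc2ccccc2)c(OC)c1 | intermediate
10 | (3S,5S)-1-(4-benzyloxy-3-methoxyphenyl)tetradecane-3,5-diol | CCCCCCCCC[C@H](O)C[C@@H](O)CCc1ccc(OCc2ccccc2)c(OC)c1 | intermediate
11 | (3S,5S)-1-(4-hydroxy-3-methoxyphenyl)tetradecane-3,5-diol | CCCCCCCCC[C@H](O)C[C@@H](O)CCc1ccc(O)c(OC)c1 | target

Total step count: 6.
Longest linear sequence: 6 steps (1 to 11); undec-1-yne enters in step 3.

Steps most likely to fail

Step 3. The risk is erosion of enantioselectivity by ligand-free background addition, competing ethyl transfer from zinc, and self-aldol condensation of the enolisable aldehyde. The fallback sets out from 4 and 5 and separates bond formation from stereocontrol. Compound 5 is deprotonated with n-BuLi (THF, −78 °C) to lithium undec-1-ynide F1, which adds to 4 to give racemic 1-(4-benzyloxy-3-methoxyphenyl)tetradec-4-yn-3-ol F2. MnO2 in CH2Cl2 oxidises this to 1-(4-benzyloxy-3-methoxyphenyl)tetradec-4-yn-3-one F3. Noyori transfer hydrogenation with RuCl[(S,S)-TsDPEN](p-cymene) in 2-propanol should then give (S)-1-(4-benzyloxy-3-methoxyphenyl)tetradec-4-yn-3-ol F4, the alkyne taking the place an aryl group has in the usual model. Alkoxide-directed trans-hydroalumination with NaAlH2(OCH2CH2OCH3)2 in THF reduces the alkyne to the (E)-alkene, and the fallback comes back to the route at 8.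

Step 4. The risk is incomplete discrimination between matched and mismatched alcohol if step 3 delivers material of low enantiomeric purity, together with slow turnover or titanium-mediated opening of the epoxy alcohol. The fallback sets out from 8 and makes the oxirane without a metal-bound hydroxyl. Silylation (TBSCl, imidazole, DMF) gives the tert-butyldimethylsilyl ether of 8 F5. Shi epoxidation with the enantiomer of the D-fructose-derived ketone (prepared from L-sorbose), KHSO5 (as 2KHSO5·KHSO4·K2SO4) and K2CO3 in MeCN/dimethoxymethane/water at 0 °C should give the tert-butyldimethylsilyl ether of 9 F6. Here the chiral dioxirane alone chooses the alkene face. Bu4NF buffered with AcOH in THF removes the silyl group without epoxide migration, and the fallback comes back to the route at 9.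

Step 5. The risk is loss of regiocontrol, with hydride attacking C5 as well as C4 and giving the 3,4-diol. The fallback sets out from 9 and lets a carbonyl group decide which C–O bond breaks. Dess–Martin oxidation (NaHCO3, CH2Cl2) gives (4R,5S)-1-(4-benzyloxy-3-methoxyphenyl)-4,5-epoxytetradecan-3-one F7. SmI2 in THF/MeOH at −90 °C cleaves only the C4–O bond α to the ketone and should give (S)-1-(4-benzyloxy-3-methoxyphenyl)-5-hydroxytetradecan-3-one F8. Evans–Saksena reduction with Me4NBH(OAc)3 in MeCN/AcOH at −20 °C delivers hydride from the C5-bound borate to the C3 ketone and should give the anti diol. The fallback comes back to the route at 10.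

Further compounds
F1 | step 3 | lithium undec-1-ynide | [Li]C#CCCCCCCCCC
F2 | step 3 | racemic 1-(4-benzyloxy-3-methoxyphenyl)tetradec-4-yn-3-ol | CCCCCCCCCC#CC(O)CCc1ccc(OCc2ccccc2)c(OC)c1
F3 | step 3 | 1-(4-benzyloxy-3-methoxyphenyl)tetradec-4-yn-3-one | CCCCCCCCCC#CC(=O)CCc1ccc(OCc2ccccc2)c(OC)c1
F4 | step 3 | (S)-1-(4-benzyloxy-3-methoxyphenyl)tetradec-4-yn-3-ol | CCCCCCCCCC#C[C@@H](O)CCc1ccc(OCc2ccccc2)c(OC)c1
F5 | step 4 | tert-butyldimethylsilyl ether of 8 | CCCCCCCCC/C=C/[C@@H](O[Si](C)(C)C(C)(C)C)CCc1ccc(OCc2ccccc2)c(OC)c1
F6 | step 4 | tert-butyldimethylsilyl ether of 9 | CCCCCCCCC[C@@H]1O[C@H]1[C@@H](O[Si](C)(C)C(C)(C)C)CCc1ccc(OCc2ccccc2)c(OC)c1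
F7 | step 5 | (4R,5S)-1-(4-benzyloxy-3-methoxyphenyl)-4,5-epoxytetradecan-3-one | CCCCCCCCC[C@@H]1O[C@H]1C(=O)CCc1ccc(OCc2ccccc2)c(OC)c1
F8 | step 5 | (S)-1-(4-benzyloxy-3-methoxyphenyl)-5-hydroxytetradecan-3-one | CCCCCCCCC[C@H](O)CC(=O)CCc1ccc(OCc2ccccc2)c(OC)c1
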